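**Plan**

Rings: A is the seven-membered ring with the exocyclic methylene, B is the seven-membered ring fused to the cyclohexene, C is the cyclohexene. The retrosynthesis removes the silyl ether, opens the bridgehead C=C of ring A (metathesis), and takes the C=CH2 of ring A and the C(CH3)=C of ring C back to two ketones. It then cuts, in one operation, the two ring-B bonds: bridge CH2 to bridgehead alkene carbon, and bridgehead CH to the B/C ring-fusion CH. Ring C falls last to a Robinson annulation.
Enabling feature: the methylene-bearing carbon of ring A and the methyl-bearing alkene carbon of ring C are 1,5-related through the bridgehead CH and the fusion CH, and the bridge CH2 is beta to the former. As ketones, the bridge CH2/bridgehead CH pair is the C=C of a vinyl ketone (acceptor at CH2, then donor at CH) and the fusion CH is the beta-carbon of a cyclohexenone. Ring B is therefore a five-carbon alkenyl-donor/enone-acceptor unit plus two carbons.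
Forward order: ring C (organocatalytic Robinson annulation), then ring B by a rhodium-catalysed conjugate addition–Michael cascade that also joins the two halves, then ring A by metathesis on a temporary exocyclic methylene that leaves as ethene.
Stereochemistry: the side-chain centre comes from (S)-citronellal and the ring-C CH from the amine catalyst. The fusion CH and the bridgehead CH come from the key step, where all new centres are epimerisable and should settle all-equatorial. The (E)-allylic alcohol comes from SeO2 oxidation.

Key step: step 9

Assumption: the (S)-diarylprolinol silyl ether shields the same enamine face as in its established aldehyde α-functionalisations, so step 1 gives the (4S) ring centre (otherwise the (R)-catalyst is used); the ring-fusion centre alpha to the ring-C ketone in 17 to 19 is drawn trans and disappears in step 11.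

**Route**

Step 1
Reactants: 1 (S)-citronellal; 2 methyl vinyl ketone
Product: 5 (4S)-4-[(2S)-6-methylhept-5-en-2-yl]cyclohex-2-en-1-one, via keto aldehyde 3 (not isolated), via aldol 4 (not isolated)
Conditions: (S)-α,α-diphenylprolinol trimethylsilyl ether (5 mol %), ethyl 3,4-dihydroxybenzoate (20 mol %), neat, 4 °C; then KOH, Bu4NOH (cat.), Et2O/THF/H2O, 40 °C
Reagents that add atoms: none
Why: Robinson annulation in two stages, an enamine-catalysed Michael addition in which the diarylprolinol ether shields one face of the (E)-enamine and so sets the new ring stereocentre (S) under catalyst control beside the untouched (S)-methyl centre of citronellal, then a base-mediated intramolecular aldol condensation to the enone.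

Step 2
Reactants: 5 enone
Product: 6 (4S)-4-[(2S,5E)-7-hydroxy-6-methylhept-5-en-2-yl]cyclohex-2-en-1-one
Conditions: SeO2 (0.3 equiv), t-BuOOH, salicylic acid (cat.), CH2Cl2, rt
Reagents that add atoms: tert-butyl hydroperoxide, CC(C)(C)OO
Why: Allylic oxidation with SeO2 (ene reaction then 2,3-sigmatropic shift) is selective for the electron-rich trisubstituted alkene and for its (E)-methyl group, so the electron-poor enone should survive and the (E)-allylic alcohol should result.

Step 3
Reactants: 6 allylic alcohol
Product: 7 tert-butyldimethylsilyl ether of 6
Conditions: TBSCl, imidazole, DMF, rt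
Reagents that add atoms: tert-butyldimethylsilyl chloride, CC(C)(C)[Si](C)(C)Cl
Why: Silylation of the primary allylic alcohol protects it from the organometallic, dehydrating and basic reagents used later.

Step 4
Reactants: 7 silyl ether
Product: 8 (4S)-2-iodo enone
Conditions: I2, pyridine, CH2Cl2, 0 °C to rt
Reagents that add atoms: iodine, II
Why: α-Iodination of the enone by the pyridine-mediated addition–iodination–elimination sequence places the halogen on the carbon that becomes the B/C ring junction and leaves the isolated trisubstituted alkene alone.

Step 5
Reactants: 9 3-bromobut-3-en-1-ol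
Product: 10 2-bromo-4-iodobut-1-ene
Conditions: I2, PPh3, imidazole, CH2Cl2, 0 °C
Reagents that add atoms: iodine, II
Why: Appel-type iodination converts the primary alcohol into the iodide by SN2 displacement of the alkoxyphosphonium ion without affecting the vinyl bromide.

Step 6
Reactants: 8 iodo enone; 10 2-bromo-4-iodobut-1-ene
Product: 12 (4S)-2-(3-bromobut-3-en-1-yl) enone, via alkylzinc iodide 11 (not isolated)
Conditions: 10, Zn dust (activated with BrCH2CH2Br and Me3SiCl), DMA, 40 °C; then 8, Pd2(dba)3 (2.5 mol %), P(2-furyl)3 (10 mol %), THF/DMA, rt
Reagents that add atoms: none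
Why: Negishi coupling, in which zinc inserts only into the primary C–I bond and oxidative addition of zerovalent palladium is far faster at the α-iodo enone than at the 1,1-disubstituted vinyl bromide, so the sp2–sp3 bond forms with enone and bromide intact.

Step 7
Reactants: 12 bromo enone
Product: 13 alkenyl pinacol boronate
Conditions: B2pin2, PdCl2(PPh3)2 (3 mol %), PPh3, KOPh, toluene, 50 °C
Reagents that add atoms: bis(pinacolato)diboron, CC1(C)OB(OC1(C)C)B1OC(C)(C)C(C)(C)O1
Why: Miyaura borylation of the vinyl bromide under the mild phenoxide conditions used for alkenyl halides turns the electrophile into the alkenyl nucleophile needed for the key step while tolerating the enone and the silyl ether.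

Step 8
Reactants: 14 pent-4-enoyl chloride
Product: 15 hepta-1,6-dien-3-one
Conditions: tributyl(vinyl)stannane, PdCl2(PPh3)2 (1 mol %), THF, 50 °C; used fresh
Reagents that add atoms: tributyl(vinyl)stannane, C=C[Sn](CCCC)(CCCC)CCCC
Why: Stille acylation (oxidative addition of the acid chloride to zerovalent palladium, vinyl transfer from tin, reductive elimination) gives the vinyl ketone directly and leaves the terminal alkene untouched.

Step 9
Reactants: 13 alkenyl boronate; 15 hepta-1,6-dien-3-one
Product: 17 trans-fused bicyclic diketone, via open-chain conjugate adduct 16 (not isolated)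
Conditions: [Rh(OH)(cod)]2 (3 mol %), KOH (0.5 equiv), 1,4-dioxane/H2O (10:1), slow addition of 15 (3 equiv), 25 °C then 40 °C
Reagents that add atoms: none
Why: Boron-to-rhodium transmetalation gives an alkenyl complex of monovalent rhodium, which inserts the C=C of vinyl ketone 15 (first new bond, alkenyl carbon to the terminal CH2) to give a rhodium oxa-π-allyl enolate; this enolate, or after protonation the hydroxide-generated enolate of 16, adds to the beta-carbon of the tethered cyclohexenone (second new bond), and protonation by water regenerates the rhodium hydroxide. The closest known reaction type is the rhodium-catalysed tandem conjugate addition–Michael cyclisation of organoboron reagents with enones (Hayashi–Miyaura addition followed by enolate Michael addition). Ring B closes in the 7-endo-trig mode, the acceptor C=C lying inside the new ring, and no other ring forms. The fusion CH next to the side-chain-bearing carbon is set by attack anti to the C4 substituent of the cyclohexenone; it, the acyl-bearing CH and the fusion CH alpha to the ring-C ketone are all epimerisable under the basic conditions (retro-Michael or enolisation), so the mixture should converge on the all-equatorial, trans-fused isomer with the acyl group trans to ring C, which is the relative configuration of the target. The step needs chemoselectivity for the external vinyl ketone over the α-substituted ring enone, secured by the far higher reactivity of vinyl ketones toward organorhodium addition and by the fact that intramolecular attack on the ring enone would be a disfavoured 5-endo insertion. It also needs regioselectivity in the Michael closure, secured because the other enolate of 16 could only close a nine-membered ring.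

Step 10
Reactants: 17 bicyclic diketone
Product: 18 tertiary methyl carbinol at the ring-C carbonyl
Conditions: MeTi(OiPr)3 (1.5 equiv), CH2Cl2, −20 °C to rt; aqueous work-up
Reagents that add atoms: methyltitanium triisopropoxide, C[Ti](OC(C)C)(OC(C)C)OC(C)C
Why: Chemoselective carbonyl addition in which the methyltitanium reagent discriminates strongly between ketones and should add to the strain-activated cyclohexanone of ring C in preference to the α-branched open-chain ketone, the configuration of the new carbinol centre being irrelevant because that carbon becomes sp2 in step 11.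

Step 11
Reactants: 18 tertiary alcohol
Product: 20 ketone with the tetrasubstituted ring-C alkene, via tertiary dichlorophosphate 19 (not isolated)
Conditions: POCl3, pyridine, 0 °C to 50 °C
Reagents that add atoms: none
Why: Dehydration by E2 elimination of the tertiary dichlorophosphate, for which the axial ring-fusion hydrogen is antiperiplanar, should follow the Zaitsev rule to the tetrasubstituted ring-C alkene and at the same time erases the ring-fusion stereocentre next to the former ketone.

Step 12
Reactants: 20 ketone
Product: 21 tetraene with the 1,1-disubstituted alkene of future ring A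
Conditions: Ph3PCH3Br, KOtBu, THF, 0 °C to rt
Reagents that add atoms: methyltriphenylphosphonium bromide, C[P+](c1ccccc1)(c1ccccc1)c1ccccc1.[Br-]
Why: Wittig methylenation of the remaining ketone installs the exocyclic methylene of ring A, and any base-induced epimerisation of the adjacent CH can only return it to the favoured trans arrangement set in step 9.

Step 13
Reactants: 21 tetraene
Product: 22 silyl ether of the target
Conditions: second-generation Hoveyda–Grubbs catalyst (5 mol %), toluene (2 mM), 80 °C
Reagents that add atoms: none
Why: Ring-closing metathesis between the terminal vinyl group and the temporary exocyclic methylene of ring B closes ring A with loss of ethene, the new bridgehead double bond being cis within the seven-membered ring and free of Bredt strain because it is trans only within the ten-membered perimeter.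

Step 14
Reactants: 22 silyl ether
Product: 23 target
Conditions: TBAF, THF, 0 °C to rt
Reagents that add atoms: none
Why: Fluoride-mediated desilylation frees the primary allylic alcohol without touching the four alkenes.

**Compound list**

1 | (S)-citronellal, (3S)-3,7-dimethyloct-6-enal | O=CC[C@@H](C)CCC=C(C)C | starting material
2 | methyl vinyl ketone (but-3-en-2-one) | CC(=O)C=C | starting material
3 | (2S,3S)-3,7-dimethyl-2-(3-oxobutyl)oct-6-enal (Michael adduct) | CC(=O)CC[C@@H]([C@@H](C)CCC=C(C)C)C=O | intermediate
4 | (4S)-3-hydroxy-4-[(2S)-6-methylhept-5-en-2-yl]cyclohexan-1-one (aldol, carbinol epimers) | O=C1CC[C@@H]([C@@H](C)CCC=C(C)C)C(O)C1 | intermediate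
5 | (4S)-4-[(2S)-6-methylhept-5-en-2-yl]cyclohex-2-en-1-one | O=C1CC[C@@H]([C@@H](C)CCC=C(C)C)C=C1 | intermediate
6 | (4S)-4-[(2S,5E)-7-hydroxy-6-methylhept-5-en-2-yl]cyclohex-2-en-1-one | O=C1CC[C@@H]([C@@H](C)CC/C=C(\C)CO)C=C1 | intermediate
7 | (4S)-4-[(2S,5E)-7-{[tert-butyl(dimethyl)silyl]oxy}-6-methylhept-5-en-2-yl]cyclohex-2-en-1-one | O=C1CC[C@@H]([C@@H](C)CC/C=C(\C)CO[Si](C)(C)C(C)(C)C)C=C1 | intermediate
8 | (4S)-2-iodo derivative of 7 (iodine on the enone α-carbon) | O=C1CC[C@@H]([C@@H](C)CC/C=C(\C)CO[Si](C)(C)C(C)(C)C)C=C1I | intermediate
9 | 3-bromobut-3-en-1-ol | OCCC(Br)=C | starting material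
10 | 2-bromo-4-iodobut-1-ene | ICCC(Br)=C | intermediate
11 | (3-bromobut-3-en-1-yl)zinc iodide | C=C(Br)CC[Zn]I | intermediate
12 | (4S)-2-(3-bromobut-3-en-1-yl)-4-[(2S,5E)-7-{[tert-butyl(dimethyl)silyl]oxy}-6-methylhept-5-en-2-yl]cyclohex-2-en-1-one | O=C1CC[C@@H]([C@@H](C)CC/C=C(\C)CO[Si](C)(C)C(C)(C)C)C=C1CCC(Br)=C | intermediate
13 | pinacol boronate of 12 (Bpin in place of Br) | O=C1CC[C@@H]([C@@H](C)CC/C=C(\C)CO[Si](C)(C)C(C)(C)C)C=C1CCC(=C)B1OC(C)(C)C(C)(C)O1 | intermediate
14 | pent-4-enoyl chloride | C=CCCC(=O)Cl | starting material
15 | hepta-1,6-dien-3-one | C=CCCC(=O)C=C | intermediate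
16 | open-chain adduct, (4S)-2-(3-methylidene-6-oxodec-9-en-1-yl) enone with the silylated side chain of 7 | O=C1CC[C@@H]([C@@H](C)CC/C=C(\C)CO[Si](C)(C)C(C)(C)C)C=C1CCC(=C)CCC(=O)CCC=C | intermediate
17 | (4S,4aS,5S,9aR)-7-methylidene-5-(pent-4-enoyl)decahydrobenzo[7]annulen-1-one with the silylated side chain at C4; trans ring fusion, acyl group trans to C4, side chain trans to C5 | C=C1CC[C@H]2C(=O)CC[C@@H]([C@@H](C)CC/C=C(\C)CO[Si](C)(C)C(C)(C)C)[C@@H]2[C@@H](C(=O)CCC=C)C1 | intermediate
18 | tertiary alcohol from methyl addition to the ring-C ketone of 17 (carbinol epimers) | C=C1CC[C@H]2C(C)(O)CC[C@@H]([C@@H](C)CC/C=C(\C)CO[Si](C)(C)C(C)(C)C)[C@@H]2[C@@H](C(=O)CCC=C)C1 | intermediate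
19 | dichlorophosphate ester of 18 | C=C1CC[C@H]2C(C)(OP(=O)(Cl)Cl)CC[C@@H]([C@@H](C)CC/C=C(\C)CO[Si](C)(C)C(C)(C)C)[C@@H]2[C@@H](C(=O)CCC=C)C1 | intermediate
20 | ketone with the tetrasubstituted C=C between the ring-fusion carbon and the methyl-bearing carbon of ring C; ring B keeps its exocyclic methylene and the pent-4-enoyl group | C=C1CCC2=C(C)CC[C@@H]([C@@H](C)CC/C=C(\C)CO[Si](C)(C)C(C)(C)C)[C@@H]2[C@@H](C(=O)CCC=C)C1 | intermediate
21 | methylenation product of 20 (hexa-1,5-dien-2-yl group on ring B) | C=C1CCC2=C(C)CC[C@@H]([C@@H](C)CC/C=C(\C)CO[Si](C)(C)C(C)(C)C)[C@@H]2[C@@H](C(=C)CCC=C)C1 | intermediate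
22 | tert-butyldimethylsilyl ether of the target | C=C1CCC=C2CCC3=C(C)CC[C@@H]([C@@H](C)CC/C=C(\C)CO[Si](C)(C)C(C)(C)C)[C@@H]3[C@@H]1C2 | intermediate
23 | CNP0289180.1, tricyclic (E)-allylic alcohol | C=C1CCC=C2CCC3=C(C)CC[C@@H]([C@@H](C)CC/C=C(\C)CO)[C@@H]3[C@@H]1C2 | target

**Count**

Total steps: 14. Longest linear sequence: 12 steps (1 to 4, 6, 7, 9 to 14).

**Steps most likely to fail**

1. Step 9. Protodeboronation of the alkenyl boronate or oligomerisation of the vinyl ketone may outrun the intermolecular 1,4-addition. The seven-membered Michael closure on the α-substituted enone may stall. Hydroxide may epimerise the γ-centre of the enone or drive aldol condensation of the 1,5-diketone. The fallback sets out from 12 and 15 and replaces the rhodium cascade by two separate operations. A palladium-catalysed reductive Heck coupling (Pd(OAc)2, PPh3, HCO2Na, DMF, 60 °C) should give the open-chain ketone 16, now isolated. DBU or catalytic KOtBu in THF at low temperature then closes ring B by intramolecular Michael addition and equilibrates the new centres. It comes back at 17 and skips step 7.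

2. Step 11. The elimination may lose regiocontrol, with proton removal from the ring CH2 or the methyl group giving trisubstituted and exocyclic isomers. The fallback fixes the position of the double bond at the Michael stage by silyl transfer; it sets out from 12 and 15 and replaces steps 7 and 9 to 12. Nickel-catalysed reductive conjugate addition (NiCl2(dme), 2,9-dimethyl-1,10-phenanthroline, Mn, Et3SiCl, DMF) should give the triethylsilyl enol ether F1 of the open-chain ketone. Catalytic Tf2NH in CH2Cl2 at −78 °C then effects an intramolecular Mukaiyama–Michael addition with silyl transfer to the ring-C triethylsilyl enol ether F2, which still carries the open-chain ketone. Wittig methylenation (Ph3PCH3Br, KOtBu) gives the methylidene enol silane F3 and lets the acyl-bearing centre settle trans. MeLi followed by PhNTf2 gives the enol triflate F4, and Me2CuLi replaces the triflate by methyl. It comes back at 21.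

3. Step 13. The ruthenium alkylidene formed at the terminal alkene may dimerise by cross-metathesis, or be held unproductively by the neighbouring 1,1-disubstituted alkene, instead of engaging the exocyclic methylene of ring B. The fallback closes ring A one stage earlier, on the ketone, where that neighbouring alkene is absent. It sets out from 20: metathesis with the same catalyst should give the tricyclic ketone F5, which is then methylenated with Ph3P=CH2 in toluene at 90 °C (or Cp2TiMe2). It comes back at 22.

**Further compounds**

F0 | step 9 | none | none
F1 | step 11 | triethylsilyl enol ether of 16 on the side toward the methylidene carbon (E/Z mixture) | O=C1CC[C@@H]([C@@H](C)CC/C=C(\C)CO[Si](C)(C)C(C)(C)C)C=C1CCC(=C)CC=C(O[Si](CC)(CC)CC)CCC=C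
F2 | step 11 | ring-C triethylsilyl enol ether of 17 (enol C=C at the ring fusion) | C=C1CCC2=C(O[Si](CC)(CC)CC)CC[C@@H]([C@@H](C)CC/C=C(\C)CO[Si](C)(C)C(C)(C)C)[C@@H]2[C@@H](C(=O)CCC=C)C1
F3 | step 11 | methylenation product of F2 | C=C1CCC2=C(O[Si](CC)(CC)CC)CC[C@@H]([C@@H](C)CC/C=C(\C)CO[Si](C)(C)C(C)(C)C)[C@@H]2[C@@H](C(=C)CCC=C)C1
F4 | step 11 | enol triflate corresponding to F3 | C=C1CCC2=C(OS(=O)(=O)C(F)(F)F)CC[C@@H]([C@@H](C)CC/C=C(\C)CO[Si](C)(C)C(C)(C)C)[C@@H]2[C@@H](C(=C)CCC=C)C1
F5 | step 13 | tricyclic ketone, 22 with C=O in place of the ring-A C=CH2 | O=C1CCC=C2CCC3=C(C)CC[C@@H]([C@@H](C)CC/C=C(\C)CO[Si](C)(C)C(C)(C)C)[C@@H]3[C@@H]1C2
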